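**Plan**
1. Retrosynthetic cuts, in order: (i) the primary ester C–O bond between the ring CH2O and the hydroxymethylglutaryl unit; (ii) the C5–H bond and both oxirane C–O bonds, back to an achiral cyclohexadienone monoketal, i.e. a p-methoxyphenol; (iii) the side-chain C1′–C2′ bond (ring-CH2 to vinyl CH) together with the C3′–CH3 bond.
2. Enabling feature: the side-chain CH2 sits on ring carbon C1 of the 7-oxabicyclo[4.1.0]heptenone, next to the C2 carbonyl. At the benzene oxidation level of that six-membered ring it is a benzylic carbon ortho to a phenol oxygen, so it can be a benzylic chloride, and the C2′=C3′(CH3) unit is the syn-methylmetalation product of a terminal alkyne.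
3. Forward: geranyl bromide is propargylated to a C13 enyne. One-pot methylalumination of the alkyne and Ni-catalysed coupling with the benzylic chloride makes two C–C bonds, sets the 2′E olefin and joins the halves. The arene (the oxidation-level helper) is then dearomatised to the dienone monoketal.
4. Rings: the carbocycle is the benzene ring of the starting aldehyde; the oxirane is closed afterwards by tartrate-mediated nucleophilic epoxidation. Ketal hydrolysis, hydroxyl-directed reduction, esterification and SEM removal finish the route.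
5. Stereochemistry: 6′E from geranyl bromide and 2′E from syn-carboalumination; C1/C6 from the tartrate-controlled epoxidation; C5 from hydride delivery anti to the oxirane. The glutarate stereocentre comes from (R)-mevalonolactone, whose C5 arm becomes the ring ester and whose C1 carboxyl ends as the free acid.

Key step: step 7

Remark: farnesyl = (2E,6E)-3,7,11-trimethyldodeca-2,6,10-trien-1-yl; TIPS = triisopropylsilyl; SEM = [2-(trimethylsilyl)ethoxy]methyl; ring locants are those of the 7-oxabicyclo[4.1.0]heptane names.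
Remark: metal salts of a product that are only protonated on aqueous work-up (acetylide, alkoxides, phenoxide) are not counted as separate compounds.
Assumption: L-diisopropyl tartrate is taken to give the required (1R,6S) epoxide in step 10, by analogy with the closest hydroxymethyl quinone monoketal cases; if the sense is opposite, D-diisopropyl tartrate is used with no other change.

Step 1
Reactants: 1 geranyl bromide, (2E)-1-bromo-3,7-dimethylocta-2,6-diene
Product: 2 (5E)-6,10-dimethylundeca-5,9-dien-1-yne
Conditions: propyne, n-BuLi (2 equiv per propyne), TMEDA, Et2O/hexane, −78 to 0 °C; then 1, −78 °C to rt; H2O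
Reagents that add atoms: propyne, CC#C
Why: Propargylic C-alkylation of 1,3-dilithiopropyne, whose sp3 carbanion end should displace the primary allylic bromide by SN2 without allylic transposition, so the E geometry of 1 is carried into the enyne and the acetylide end is protonated on work-up.

Step 2
Reactants: 3 4-bromo-2,5-dimethoxybenzaldehyde
Product: 4 4-bromo-2-hydroxy-5-methoxybenzaldehyde
Conditions: BCl3 (1.2 equiv), CH2Cl2, −78 to 0 °C; H2O
Reagents that add atoms: none
Why: Chelation-assisted Lewis-acid O-demethylation, in which BCl3 bound to the aldehyde oxygen should cleave only the ortho methoxy group and leave the 5-methoxy group (the future ketal carbon) intact.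

Step 3
Reactants: 4 4-bromo-2-hydroxy-5-methoxybenzaldehyde
Product: 5 2-hydroxy-4-(hydroxymethyl)-5-methoxybenzaldehyde
Conditions: Bu3SnCH2OH, Pd(PPh3)4 (5 mol %), 1,4-dioxane, 90 °C
Reagents that add atoms: (tributylstannyl)methanol, CCCC[Sn](CCCC)(CCCC)CO
Why: Migita–Kosugi–Stille hydroxymethylation of the aryl bromide under neutral conditions that should tolerate the free salicylaldehyde unit.

Step 4
Reactants: 5 2-hydroxy-4-(hydroxymethyl)-5-methoxybenzaldehyde
Product: 6 5-methoxy-2-[(triisopropylsilyl)oxy]-4-{[(triisopropylsilyl)oxy]methyl}benzaldehyde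
Conditions: TIPSOTf (2.3 equiv), 2,6-lutidine, CH2Cl2, 0 °C
Reagents that add atoms: triisopropylsilyl trifluoromethanesulfonate, CC(C)[Si](C(C)C)(C(C)C)OS(=O)(=O)C(F)(F)F
Why: Silyl ether formation on both hydroxyls with a silyl triflate; the bulky TIPS group is chosen so that the aryl silyl ether should not migrate to the neighbouring benzylic oxygen in step 5, and both groups leave together in step 8.

Step 5
Reactants: 6 5-methoxy-2-[(triisopropylsilyl)oxy]-4-{[(triisopropylsilyl)oxy]methyl}benzaldehyde
Product: 7 {5-methoxy-2-[(triisopropylsilyl)oxy]-4-{[(triisopropylsilyl)oxy]methyl}phenyl}methanol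
Conditions: DIBAL-H (1.1 equiv), CH2Cl2, −78 °C; Rochelle salt
Reagents that add atoms: none
Why: Hydride reduction of the aldehyde at low temperature, where the aluminium alkoxide is a poor nucleophile towards silicon and the aryl O-silyl group should stay in place.

Step 6
Reactants: 7 {5-methoxy-2-[(triisopropylsilyl)oxy]-4-{[(triisopropylsilyl)oxy]methyl}phenyl}methanol
Product: 8 1-(chloromethyl)-5-methoxy-2-[(triisopropylsilyl)oxy]-4-{[(triisopropylsilyl)oxy]methyl}benzene
Conditions: PPh3, NCS (premixed), CH2Cl2, 0 °C; used directly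
Reagents that add atoms: N-chlorosuccinimide, O=C1CCC(=O)N1Cl
Why: Appel-type chlorination through the alkoxyphosphonium ion should give the benzylic chloride under neutral conditions that leave both silyl ethers untouched.

Step 7
Reactants: 2 (5E)-6,10-dimethylundeca-5,9-dien-1-yne; 8 1-(chloromethyl)-5-methoxy-2-[(triisopropylsilyl)oxy]-4-{[(triisopropylsilyl)oxy]methyl}benzene
Product: 10 1-methoxy-4-[(triisopropylsilyl)oxy]-2-{[(triisopropylsilyl)oxy]methyl}-5-farnesylbenzene, via dimethylalkenylalane 9 (not isolated)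
Conditions: Me3Al (2 equiv), Cp2ZrCl2 (25 mol %), (CH2Cl)2, rt; volatiles removed; THF, then 8 (0.8 equiv), NiCl2(PPh3)2/n-BuLi (5 mol % Ni(0)), 0 °C to rt
Reagents that add atoms: trimethylaluminium, C[Al](C)C
Why: Zr-catalysed methylalumination (Negishi carboalumination) adds CH3–Al across the terminal alkyne of 2 in a syn fashion with the methyl on the internal carbon, so alane 9 carries the C3′ methyl and the 2′E geometry; after removal of excess Me3Al, Ni(0) inserts into the benzylic C–Cl bond of 8, the alkenyl group passes from aluminium to nickel with retention, and reductive elimination forms the C1′–C2′ bond. The closest known reaction type is the one-pot carboalumination/Ni(0)- or Pd(0)-catalysed coupling of prenylogous alkynes with chloromethyl arenes and chloromethyl quinones used for ubiquinone- and vitamin K-type side chains. No ring is closed and no stereocentre is formed; the stereo-element created is the trisubstituted C2′=C3′ double bond, whose E configuration is fixed by the syn addition (CH3 and Al cis) and by retention in the coupling. The step needs regioselective methylalumination (secured by the terminal alkyne, Al going to the CH terminus), chemoselectivity over the two trisubstituted olefins of 2 (which do not carbometalate), and bond formation at the benzylic carbon only. The last point is secured by the pairing itself, because an alkenyl nucleophile and a benzylic electrophile have no SN2′ or E/Z-scrambling pathway of the kind open to an aryl metal and a farnesyl halide. The silyl ethers and the methyl ether of 8 should be inert to the alane and to Ni(0).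

Step 8
Reactants: 10 1-methoxy-4-[(triisopropylsilyl)oxy]-2-{[(triisopropylsilyl)oxy]methyl}-5-farnesylbenzene
Product: 11 5-(hydroxymethyl)-4-methoxy-2-farnesylphenol
Conditions: TBAF (2.5 equiv), THF, 0 °C to rt; aq. NH4Cl
Reagents that add atoms: none
Why: Fluoride-mediated cleavage of the aryl and the alkyl silyl ether in one operation, leaving the free phenol needed for dearomatisation and the free primary alcohol needed to anchor the epoxidation.

Step 9
Reactants: 11 5-(hydroxymethyl)-4-methoxy-2-farnesylphenol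
Product: 12 5-(hydroxymethyl)-4,4-dimethoxy-2-farnesylcyclohexa-2,5-dien-1-one
Conditions: PhI(OAc)2 (1.1 equiv), MeOH, 0 °C
Reagents that add atoms: methanol, CO
Why: Hypervalent-iodine oxidative dearomatisation of a p-methoxyphenol, in which methanol traps the phenoxenium ion at the methoxy-bearing para carbon, so the carbonyl should end up next to the farnesyl-bearing carbon and the ketal next to the hydroxymethyl-bearing carbon.

Step 10
Reactants: 12 5-(hydroxymethyl)-4,4-dimethoxy-2-farnesylcyclohexa-2,5-dien-1-one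
Product: 13 (1R,6S)-4-(hydroxymethyl)-5,5-dimethoxy-1-farnesyl-7-oxabicyclo[4.1.0]hept-3-en-2-one
Conditions: Ph3COOH, NaHMDS, L-DIPT, 4 Å MS, toluene, −78 to −40 °C
Reagents that add atoms: trityl hydroperoxide, OOC(c1ccccc1)(c1ccccc1)c1ccccc1
Why: Tartrate-mediated asymmetric nucleophilic (Weitz–Scheffer) epoxidation, in which the sodium alkoxide of the hydroxymethyl group anchors the tartrate–peroxide aggregate, the peroxide adds to the unsubstituted β-carbon of the farnesyl-bearing enone (the other β-carbon is fully substituted) on the face chosen by the tartrate, and 3-exo-tet closure of the enolate onto the O–O bond should give the cis-fused oxirane with both stereocentres (1R,6S).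

Step 11
Reactants: 13 (1R,6S)-4-(hydroxymethyl)-5,5-dimethoxy-1-farnesyl-7-oxabicyclo[4.1.0]hept-3-en-2-one
Product: 14 (1R,6S)-4-(hydroxymethyl)-1-farnesyl-7-oxabicyclo[4.1.0]hept-3-ene-2,5-dione
Conditions: 48% aq. HF, MeCN, 0 °C to rt
Reagents that add atoms: water, O
Why: Acid-catalysed hydrolysis of the dimethyl ketal to the ene-dione; the oxirane is deactivated by the flanking carbonyl groups and, like the farnesyl olefins, should tolerate aqueous HF in acetonitrile.

Step 12
Reactants: 14 (1R,6S)-4-(hydroxymethyl)-1-farnesyl-7-oxabicyclo[4.1.0]hept-3-ene-2,5-dione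
Product: 15 (1R,5R,6R)-5-hydroxy-4-(hydroxymethyl)-1-farnesyl-7-oxabicyclo[4.1.0]hept-3-en-2-one
Conditions: Me4NBH(OAc)3, MeCN/AcOH, −30 °C
Reagents that add atoms: none
Why: Hydroxyl-directed (Evans–Saksena) reduction, in which the triacetoxyborohydride exchanges onto the primary hydroxyl and delivers hydride intramolecularly only to the adjacent C5 carbonyl (C2 is out of reach), from the face anti to the oxirane oxygen (Felkin–Anh and steric control), which should give the 5R carbinol cis to the epoxide.

Step 13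
Reactants: 16 (R)-mevalonolactone, (4R)-4-hydroxy-4-methyloxan-2-one
Product: 18 [2-(trimethylsilyl)ethoxy]methyl (3R)-3,5-dihydroxy-3-methylpentanoate, via potassium mevalonate 17 (not isolated)
Conditions: KOH (1.0 equiv), H2O/MeOH, rt; evaporation, toluene azeotrope; SEMCl, DMF, 0 °C
Reagents that add atoms: potassium hydroxide, [K+].[OH-]; [2-(trimethylsilyl)ethoxy]methyl chloride, C[Si](C)(C)CCOCCl
Why: Lactone saponification followed by O-alkylation of the dry carboxylate with the reactive chloromethyl ether, which masks the original C1 carboxyl and frees the C5 hydroxyl without touching the stereocentre.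

Step 14
Reactants: 18 [2-(trimethylsilyl)ethoxy]methyl (3R)-3,5-dihydroxy-3-methylpentanoate
Product: 19 (3R)-3-hydroxy-3-methyl-5-oxo-5-{[2-(trimethylsilyl)ethoxy]methoxy}pentanoic acid
Conditions: TEMPO (cat.), PhI(OAc)2 (2.2 equiv), MeCN/H2O, 0 °C to rt
Reagents that add atoms: water, O
Why: TEMPO/PhI(OAc)2 oxidation of the primary alcohol to the carboxylic acid through the aldehyde hydrate; the tertiary alcohol cannot be oxidised and the stereocentre is not involved.

Step 15
Reactants: 15 (1R,5R,6R)-5-hydroxy-4-(hydroxymethyl)-1-farnesyl-7-oxabicyclo[4.1.0]hept-3-en-2-one; 19 (3R)-3-hydroxy-3-methyl-5-oxo-5-{[2-(trimethylsilyl)ethoxy]methoxy}pentanoic acid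
Product: 20 [(1R,5R,6R)-5-hydroxy-2-oxo-1-farnesyl-7-oxabicyclo[4.1.0]hept-3-en-4-yl]methyl [2-(trimethylsilyl)ethoxy]methyl (3R)-3-hydroxy-3-methylpentanedioate
Conditions: EDC·HCl (1.2 equiv), DMAP (cat.), CH2Cl2, −20 to 0 °C
Reagents that add atoms: none
Why: Steglich-type carbodiimide esterification, in which the primary allylic hydroxyl should react much faster than the hindered secondary carbinol next to the oxirane and than the tertiary hydroxyl of 19.

Step 16
Reactants: 20 [(1R,5R,6R)-5-hydroxy-2-oxo-1-farnesyl-7-oxabicyclo[4.1.0]hept-3-en-4-yl]methyl [2-(trimethylsilyl)ethoxy]methyl (3R)-3-hydroxy-3-methylpentanedioate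
Product: 21 (3S)-3-hydroxy-5-{[(1R,5R,6R)-5-hydroxy-2-oxo-1-farnesyl-7-oxabicyclo[4.1.0]hept-3-en-4-yl]methoxy}-3-methyl-5-oxopentanoic acid (target)
Conditions: 48% aq. HF, MeCN, 0 °C
Reagents that add atoms: none
Why: Fluoride/acid-induced fragmentation of the SEM ester (attack at silicon, loss of ethene and formaldehyde) should free the carboxylic acid under the conditions the epoxyquinol already met in step 11; the descriptor changes from 3R to 3S only because the CIP priorities of the two arms change.

**Compound list**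
1 | geranyl bromide, (2E)-1-bromo-3,7-dimethylocta-2,6-diene | CC(C)=CCC/C(C)=C/CBr | starting material
2 | (5E)-6,10-dimethylundeca-5,9-dien-1-yne | CC(C)=CCC/C(C)=C/CCC#C | intermediate
3 | 4-bromo-2,5-dimethoxybenzaldehyde | O=Cc1cc(OC)c(Br)cc1OC | starting material
4 | 4-bromo-2-hydroxy-5-methoxybenzaldehyde | O=Cc1cc(OC)c(Br)cc1O | intermediate
5 | 2-hydroxy-4-(hydroxymethyl)-5-methoxybenzaldehyde | O=Cc1cc(OC)c(CO)cc1O | intermediate
6 | 5-methoxy-2-[(triisopropylsilyl)oxy]-4-{[(triisopropylsilyl)oxy]methyl}benzaldehyde | O=Cc1cc(OC)c(CO[Si](C(C)C)(C(C)C)C(C)C)cc1O[Si](C(C)C)(C(C)C)C(C)C | intermediate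
7 | {5-methoxy-2-[(triisopropylsilyl)oxy]-4-{[(triisopropylsilyl)oxy]methyl}phenyl}methanol | OCc1cc(OC)c(CO[Si](C(C)C)(C(C)C)C(C)C)cc1O[Si](C(C)C)(C(C)C)C(C)C | intermediate
8 | 1-(chloromethyl)-5-methoxy-2-[(triisopropylsilyl)oxy]-4-{[(triisopropylsilyl)oxy]methyl}benzene | ClCc1cc(OC)c(CO[Si](C(C)C)(C(C)C)C(C)C)cc1O[Si](C(C)C)(C(C)C)C(C)C | intermediate
9 | dimethyl[(1E,5E)-2,6,10-trimethylundeca-1,5,9-trien-1-yl]alumane | CC(C)=CCC/C(C)=C/CC/C(C)=C/[Al](C)C | intermediate (not isolated)
10 | 1-methoxy-4-[(triisopropylsilyl)oxy]-2-{[(triisopropylsilyl)oxy]methyl}-5-[(2E,6E)-3,7,11-trimethyldodeca-2,6,10-trien-1-yl]benzene | CC(C)=CCC/C(C)=C/CC/C(C)=C/Cc1cc(OC)c(CO[Si](C(C)C)(C(C)C)C(C)C)cc1O[Si](C(C)C)(C(C)C)C(C)C | intermediate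
11 | 5-(hydroxymethyl)-4-methoxy-2-[(2E,6E)-3,7,11-trimethyldodeca-2,6,10-trien-1-yl]phenol | CC(C)=CCC/C(C)=C/CC/C(C)=C/Cc1cc(OC)c(CO)cc1O | intermediate
12 | 5-(hydroxymethyl)-4,4-dimethoxy-2-[(2E,6E)-3,7,11-trimethyldodeca-2,6,10-trien-1-yl]cyclohexa-2,5-dien-1-one | CC(C)=CCC/C(C)=C/CC/C(C)=C/CC1=CC(OC)(OC)C(CO)=CC1=O | intermediate
13 | (1R,6S)-4-(hydroxymethyl)-5,5-dimethoxy-1-[(2E,6E)-3,7,11-trimethyldodeca-2,6,10-trien-1-yl]-7-oxabicyclo[4.1.0]hept-3-en-2-one | CC(C)=CCC/C(C)=C/CC/C(C)=C/C[C@@]12O[C@@H]1C(OC)(OC)C(CO)=CC2=O | intermediate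
14 | (1R,6S)-4-(hydroxymethyl)-1-[(2E,6E)-3,7,11-trimethyldodeca-2,6,10-trien-1-yl]-7-oxabicyclo[4.1.0]hept-3-ene-2,5-dione | CC(C)=CCC/C(C)=C/CC/C(C)=C/C[C@@]12O[C@@H]1C(=O)C(CO)=CC2=O | intermediate
15 | (1R,5R,6R)-5-hydroxy-4-(hydroxymethyl)-1-[(2E,6E)-3,7,11-trimethyldodeca-2,6,10-trien-1-yl]-7-oxabicyclo[4.1.0]hept-3-en-2-one | CC(C)=CCC/C(C)=C/CC/C(C)=C/C[C@@]12O[C@@H]1[C@H](O)C(CO)=CC2=O | intermediate
16 | (R)-mevalonolactone, (4R)-4-hydroxy-4-methyloxan-2-one | C[C@]1(O)CC(=O)OCC1 | starting material
17 | potassium (3R)-3,5-dihydroxy-3-methylpentanoate | C[C@](O)(CC(=O)[O-])CCO.[K+] | intermediate (not isolated)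
18 | [2-(trimethylsilyl)ethoxy]methyl (3R)-3,5-dihydroxy-3-methylpentanoate | C[C@](O)(CC(=O)OCOCC[Si](C)(C)C)CCO | intermediate
19 | (3R)-3-hydroxy-3-methyl-5-oxo-5-{[2-(trimethylsilyl)ethoxy]methoxy}pentanoic acid | C[C@](O)(CC(=O)OCOCC[Si](C)(C)C)CC(=O)O | intermediate
20 | {(1R,5R,6R)-5-hydroxy-2-oxo-1-[(2E,6E)-3,7,11-trimethyldodeca-2,6,10-trien-1-yl]-7-oxabicyclo[4.1.0]hept-3-en-4-yl}methyl [2-(trimethylsilyl)ethoxy]methyl (3R)-3-hydroxy-3-methylpentanedioate | CC(C)=CCC/C(C)=C/CC/C(C)=C/C[C@@]12O[C@@H]1[C@H](O)C(COC(=O)C[C@@](C)(O)CC(=O)OCOCC[Si](C)(C)C)=CC2=O | intermediate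
21 | (3S)-3-hydroxy-5-{[(1R,5R,6R)-5-hydroxy-2-oxo-1-[(2E,6E)-3,7,11-trimethyldodeca-2,6,10-trien-1-yl]-7-oxabicyclo[4.1.0]hept-3-en-4-yl]methoxy}-3-methyl-5-oxopentanoic acid | CC(C)=CCC/C(C)=C/CC/C(C)=C/C[C@@]12O[C@@H]1[C@H](O)C(COC(=O)C[C@@](C)(O)CC(=O)O)=CC2=O | target

**Totals and risks**
Total step count: 16. Longest linear sequence: 13 steps (from 3 through steps 2–12, 15 and 16).

Most likely to fail:

(1) Step 10. The sodium tartrate–peroxide aggregate may discriminate the two faces of the dienone weakly or in the wrong sense, or untemplated background epoxidation may erode the enantiomeric purity. The fallback sets out from 12 and returns at 13, and replaces alkoxide-anchored tartrate control by ion pairing with a chiral ammonium cation. The primary hydroxyl of 12 is silylated (TBSCl, imidazole, DMF) to give 5-{[(tert-butyldimethylsilyl)oxy]methyl}-4,4-dimethoxy-2-farnesylcyclohexa-2,5-dien-1-one F1. Nucleophilic epoxidation under chiral phase-transfer catalysis (N-benzylcinchonidinium chloride or its cinchoninium pseudo-enantiomer, whichever shields the unwanted face, t-BuOOH, aq. NaOH, toluene, 0 °C) should give (1R,6S)-4-{[(tert-butyldimethylsilyl)oxy]methyl}-5,5-dimethoxy-1-farnesyl-7-oxabicyclo[4.1.0]hept-3-en-2-one F2. Desilylation (HF·pyridine, THF) then gives 13.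

(2) Step 12. Hydride may be delivered to the oxirane face of the C5 carbonyl, or the two faces may be poorly discriminated, so that the C5 epimer forms. The fallback sets out from 14 and returns at 20, and corrects the centre by SN2 inversion instead of by face-selective reduction. The epimeric product (1R,5S,6R)-5-hydroxy-4-(hydroxymethyl)-1-farnesyl-7-oxabicyclo[4.1.0]hept-3-en-2-one F3 is esterified at the primary hydroxyl with 19 (EDC·HCl, DMAP) to give [(1R,5S,6R)-5-hydroxy-2-oxo-1-farnesyl-7-oxabicyclo[4.1.0]hept-3-en-4-yl]methyl SEM (3R)-3-hydroxy-3-methylpentanedioate F4. Mitsunobu inversion of the secondary carbinol with chloroacetic acid (PPh3, DIAD, THF) should give [(1R,5R,6R)-5-(chloroacetoxy)-2-oxo-1-farnesyl-7-oxabicyclo[4.1.0]hept-3-en-4-yl]methyl SEM (3R)-3-hydroxy-3-methylpentanedioate F5. Selective removal of the chloroacetyl group (thiourea, NaHCO3, EtOH) then gives 20.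

(3) Step 7. The alane may be protodemetalated before coupling, residual Me3Al may transfer methyl to the benzylic position, or the benzylic chloride may homocouple at Ni(0). The fallback sets out from 2 and 8 and returns at 10, with the polarity of the partners reversed. Alkyne 2 is methylaluminated as before and alane 9 is quenched with iodine to give (1E,5E)-1-iodo-2,6,10-trimethylundeca-1,5,9-triene F6, which is purified. Chloride 8 is converted by zinc insertion (Zn dust, LiCl, THF) into chloro({5-methoxy-2-[(triisopropylsilyl)oxy]-4-{[(triisopropylsilyl)oxy]methyl}phenyl}methyl)zinc F7. Negishi coupling of F7 with F6 (Pd(PPh3)4, THF, rt) should give 10 with retention of the olefin geometry.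

**Further compounds**
F1 | step 10 | 5-{[(tert-butyldimethylsilyl)oxy]methyl}-4,4-dimethoxy-2-[(2E,6E)-3,7,11-trimethyldodeca-2,6,10-trien-1-yl]cyclohexa-2,5-dien-1-one | CC(C)=CCC/C(C)=C/CC/C(C)=C/CC1=CC(OC)(OC)C(CO[Si](C)(C)C(C)(C)C)=CC1=O
F2 | step 10 | (1R,6S)-4-{[(tert-butyldimethylsilyl)oxy]methyl}-5,5-dimethoxy-1-[(2E,6E)-3,7,11-trimethyldodeca-2,6,10-trien-1-yl]-7-oxabicyclo[4.1.0]hept-3-en-2-one | CC(C)=CCC/C(C)=C/CC/C(C)=C/C[C@@]12O[C@@H]1C(OC)(OC)C(CO[Si](C)(C)C(C)(C)C)=CC2=O
F3 | step 12 | (1R,5S,6R)-5-hydroxy-4-(hydroxymethyl)-1-[(2E,6E)-3,7,11-trimethyldodeca-2,6,10-trien-1-yl]-7-oxabicyclo[4.1.0]hept-3-en-2-one | CC(C)=CCC/C(C)=C/CC/C(C)=C/C[C@@]12O[C@@H]1[C@@H](O)C(CO)=CC2=O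
F4 | step 12 | {(1R,5S,6R)-5-hydroxy-2-oxo-1-[(2E,6E)-3,7,11-trimethyldodeca-2,6,10-trien-1-yl]-7-oxabicyclo[4.1.0]hept-3-en-4-yl}methyl [2-(trimethylsilyl)ethoxy]methyl (3R)-3-hydroxy-3-methylpentanedioate | CC(C)=CCC/C(C)=C/CC/C(C)=C/C[C@@]12O[C@@H]1[C@@H](O)C(COC(=O)C[C@@](C)(O)CC(=O)OCOCC[Si](C)(C)C)=CC2=O
F5 | step 12 | {(1R,5R,6R)-5-[(chloroacetyl)oxy]-2-oxo-1-[(2E,6E)-3,7,11-trimethyldodeca-2,6,10-trien-1-yl]-7-oxabicyclo[4.1.0]hept-3-en-4-yl}methyl [2-(trimethylsilyl)ethoxy]methyl (3R)-3-hydroxy-3-methylpentanedioate | CC(C)=CCC/C(C)=C/CC/C(C)=C/C[C@@]12O[C@@H]1[C@H](OC(=O)CCl)C(COC(=O)C[C@@](C)(O)CC(=O)OCOCC[Si](C)(C)C)=CC2=O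
F6 | step 7 | (1E,5E)-1-iodo-2,6,10-trimethylundeca-1,5,9-triene | CC(C)=CCC/C(C)=C/CC/C(C)=C/I
F7 | step 7 | chloro({5-methoxy-2-[(triisopropylsilyl)oxy]-4-{[(triisopropylsilyl)oxy]methyl}phenyl}methyl)zinc | Cl[Zn]Cc1cc(OC)c(CO[Si](C(C)C)(C(C)C)C(C)C)cc1O[Si](C(C)C)(C(C)C)C(C)C
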